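Remark on the chemistry: the target has no stereocentre. Compounds 3, 4, 10, 21 and 22 carry enolisable stereocentres and are taken as racemates or diastereomer mixtures, which is harmless because each of these carbons ends up sp2.

## The problem

The target is a flavonol: a 5,7-dihydroxychromen-4-one (rings A and C) with a hydroxyl at C3 and, at C2, a phenolic ring B whose 4'-hydroxyl is flanked by 3-methylbut-2-enyl (prenyl) groups at C3' and C5'. With no stereocentre, the difficulties are constitutional and chemoselective. The prenyl alkenes are the fragile part: strong acid adds the neighbouring 4'-OH across them to give chromans, electrophilic oxidants epoxidise them and hydrogenation saturates them. This excludes benzyl ethers, peracid or dioxirane hydroxylation of C3 and harsh ether cleavage. The C3 oxygen must therefore arrive inside a building block, and the hydroxyls at C3, C5, C7 and C4' need masks that leave under mild conditions. Installing two prenyl groups ortho to one phenol by alkylation is unselective (O- against C-alkylation, mono against bis, linear against reverse prenyl). The enabling feature is the local symmetry of ring B: C4' with its oxygen sits between identical carbons C3' and C5', each carrying the same side chain, and C1' opposite carries the only other carbon substituent. C3'–C4'–C5' with both prenyl groups thus maps onto one symmetric ketone and C2'–C1'–C6' onto a 2-substituted malonaldehyde, so ring B can be assembled from acyclic parts.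

## Retrosynthesis

**Ring C and the protecting groups.** Cutting O1–C2 of target 23 opens ring C to the ortho-hydroxyaryl 2-hydroxy-1,3-diketone 22, which is handled as its penta-acetal 21. Closing ring C last by cyclodehydration is preferred over hydroxylating C3 of a finished flavone, because every reagent for that oxidation would also attack the prenyl alkenes. In 21 the C3 oxygen is already present. The forward step must cleave five methoxymethyl ethers and dehydrate without adding the freed 4'-OH to a prenyl group.

**The C2–C3 bond.** Diketone 21 is cut between C2 and C3 into ketone 20 (ring A, C4, C3 and its oxygen) and benzoate 13 (ring B and C2). The other cut, C3–C4, would need an acyl donor flanked by two ortho oxygens, which is a poor electrophile. Here the hindered partner is the nucleophile and the unhindered ester the electrophile, and the shielding of the carbonyl of 20 also suppresses its self-condensation. The forward reaction is a crossed Claisen condensation. It tolerates no acidic OH, so both partners are fully protected.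

**The C4–C4a bond.** Ketone 20 is cut at the aryl–carbonyl bond into arene 15 and the glycolic Weinreb amide 18. An acid-mediated acylation of phloroglucinol 14 could not carry an acid-labile ether on the two-carbon unit; ortho-lithiation of 15 (via 19) can. Arene 15 comes from 14 by acetal protection; 18 comes from methyl glycolate 16 through ether 17.

**Ring B (key disconnection).** Benzoate 13 is the protected form of phenol 12. Cutting C2'–C3' and C5'–C6' of 12 gives ketone 6 and dialdehyde 9. The alternative of substituting a preformed phenol twice ortho to its hydroxyl has the selectivity problems named above, whereas here both prenyl groups are already on 6. The simplification is large: a pentasubstituted arene becomes two symmetric acyclic fragments. The forward reaction must favour cross-condensation over self-aldolisation of 6 and must leave ester and alkenes intact; it proceeds through enone 10 and dienone 11.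

**The acyclic fragments.** Ketone 6 is cut at both Cα–CH2 bonds to 1-bromo-3-methylbut-2-ene 2 and the acetone equivalent 1, whose two ester groups activate each α-carbon in turn and are removed by decarboxylation (via 3, 4 and 5). Dialdehyde 9 is cut at C1'–CHO: formylation of ester 7, which already holds one masked aldehyde, then unmasking of 8.

## Roads not taken

**Alternative 1:** Cut C4–C4a and C8a–O1, making ring A an aryne. Forward, CsF releases the aryne from silyl triflate A3; the carboxylate of arylpropiolic acid A2 adds through oxygen to the aryne carbon remote from the neighbouring acetal oxygen, and the aryl anion then takes the acyl group to give ynone A1.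
- Merits: one step acylates ring A and leaves exactly the one free phenol needed for ring C, with regiochemistry fixed by the 3-alkoxy group. No organolithium or hydride base is needed. In these respects it is better than steps 9 and 10.
- Weak points: A1 closes (6-endo) to a flavone without oxygen at C3, so a C3 hydroxylation would have to follow in the presence of two oxidisable alkenes, and 5-exo closure to an aurone competes. A3 needs several steps, and A2 still requires the diprenylated ring B plus a two-carbon homologation.
- Comparison: the chosen plan sets against its convergence that the C3 oxygen is built in through 18 and that ring B, which this road leaves open, is solved by step 4.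

**Alternative 2:** Cut C4–C4a, C3–C4 and O1–C2 at once. Forward, iodophenol A5 and arylacetylene A6 are joined under carbonylative conditions with PdCl2(PPh3)2 in diethylamine to close ring C as flavone A4.
- Merits: three bonds and ring C in a single mild, base-only step that tolerates prenyl groups. For building the tricyclic core it is shorter than the chosen plan.
- Weak points: A4 again lacks the C3 hydroxyl, which is the one functional group that cannot be added late here. Aurone formation by 5-exo closure is a known side path. A6 needs ring B plus an ethynyl group, and A5 needs a selectively mono-iodinated, mono-unprotected phloroglucinol.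
- Comparison: the chosen plan needs more steps for ring C but no oxidation at all, and its ring B synthesis could equally serve A6.

**Alternative 3:** Cut C4a–C5 inside ring A. Forward, base folds the cinnamoyl triketo ester A8 so that its C6 methylene attacks the ester carbonyl, giving chalcone A7.
- Merits: ring A is made from an acyclic chain with no protecting groups and inherent acylation regiochemistry. It is the most economical road in protecting groups.
- Weak points: A8 has three acidic methylenes and four carbonyls, so aldol closure to a resorcylate and lactonisation to pyrones compete. A7, with three free phenols, must then be oxidatively cyclised with alkaline H2O2, which for chalcones oxygenated at both ortho positions tends to give aurones. The ring B aldehyde is still required.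
- Comparison: the chosen plan spends more protecting-group steps, but each carbon–carbon bond formation in it has a single constitutional outcome.

Key step: step 4

## Route

**Step 1**
Reactants: 1 diethyl 3-oxopentanedioate; 2 1-bromo-3-methylbut-2-ene (2 equiv)
Product: 4 diethyl 2,4-bis(3-methylbut-2-enyl)-3-oxopentanedioate, via monoprenyl keto diester 3 (not isolated)
Conditions: NaH (1.05 equiv), THF, 0 °C, then 2 (1.0 equiv), 20 °C; repeated once in the same flask
Reagents that add atoms: none
Why: C-alkylation of a β-keto ester sodium enolate (acetoacetic ester alkylation) by SN2 at the primary allylic bromide gives the linear prenyl group. After the first alkylation the unsubstituted C4 methylene of 3 is the more acidic site, so the second prenyl group should enter at the other α-carbon.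

**Step 2**
Reactants: 4 diethyl 2,4-bis(3-methylbut-2-enyl)-3-oxopentanedioate
Product: 6 2,10-dimethylundeca-2,9-dien-6-one, via keto diacid 5 (not isolated)
Conditions: NaOH (aq., 1 M), EtOH, 20 °C; then HCl (aq.) to pH 3, 50 °C
Reagents that add atoms: none
Why: Ketonic cleavage of the acetoacetic ester synthesis: saponification, then twofold decarboxylation of the β-keto diacid through its cyclic six-membered transition state. Dilute base and pH 3 at 50 °C should not hydrate the trisubstituted alkenes.

**Step 3**
Reactants: 7 ethyl 3,3-diethoxypropanoate
Product: 9 ethyl 2-formyl-3-oxopropanoate, via formylated acetal 8 (not isolated)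
Conditions: NaH, HCO2Et, THF, 0 → 20 °C; then HCl (aq., 2 M), 0 → 20 °C
Reagents that add atoms: ethyl formate, CCOC=O; water, O
Why: Crossed Claisen formylation of the ester enolate with a non-enolisable formate is driven by formation of the stabilised sodium enolate of 8. Aqueous acid then hydrolyses the diethyl acetal to the second aldehyde, and 9 is obtained as its stable enol.

**Step 4 (key step)**
Reactants: 6 2,10-dimethylundeca-2,9-dien-6-one; 9 ethyl 2-formyl-3-oxopropanoate
Product: 12 ethyl 4-hydroxy-3,5-bis(3-methylbut-2-enyl)benzoate, via open-chain enone aldehyde 10 (not isolated), via cyclohexadienone tautomer 11 (not isolated)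
Conditions: NaOH (aq., 2.5 equiv), EtOH, 20 °C; then AcOH to pH 5
Reagents that add atoms: none
Why: This is the base-mediated [3+3] phenol synthesis from a ketone with two α-methylene groups and a 2-substituted malonaldehyde, established for 2-nitromalonaldehyde with dialkyl ketones and applied here to the ester analogue. Hydroxide forms the enolate of 6, which adds to one formyl carbon of 9 (present as its delocalised sodium enolate); loss of water gives enone 10 and the C2'–C3' bond. The second α-methylene of the same ketone is then enolised and attacks the remaining formyl group in a 6-(enolendo)-exo-trig intramolecular aldol, forming C5'–C6' and closing ring B; dehydration gives cross-conjugated dienone 11. The hydrogen left on C1' of 11 is α to the ester and vinylogously α to the ketone, so it is removed at once and the phenolate of 12 results; this aromatisation is irreversible and draws the reversible aldol equilibria forward. No stereocentre is created. Only one constitution is possible because both partners are symmetric and 9 cannot enolise anywhere but at its central carbon; the needed selectivity is cross-condensation over self-aldolisation of 6, secured because only the cross product reaches an aromatic sink. The trisubstituted alkenes are inert to dilute hydroxide, and the ester is deactivated towards saponification because it is part of an enolate or phenolate anion at every stage.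

**Step 5**
Reactants: 12 ethyl 4-hydroxy-3,5-bis(3-methylbut-2-enyl)benzoate
Product: 13 ethyl 4-(methoxymethoxy)-3,5-bis(3-methylbut-2-enyl)benzoate
Conditions: NaH, MOMCl, DMF, 0 → 20 °C
Reagents that add atoms: chloromethyl methyl ether, COCCl
Why: O-Alkylation of the sodium phenoxide (Williamson type) with a small, very reactive electrophile should overcome the two ortho substituents. The acetal removes the acidic OH that would otherwise turn the ester into an unreactive phenoxide-benzoate in step 10.

**Step 6**
Reactants: 14 phloroglucinol (benzene-1,3,5-triol)
Product: 15 1,3,5-tris(methoxymethoxy)benzene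
Conditions: NaH, MOMCl, DMF, 0 → 20 °C
Reagents that add atoms: chloromethyl methyl ether, COCCl
Why: Exhaustive O-alkylation of the triphenoxide; the hard oxocarbenium-like electrophile reacts at oxygen and not at the ring carbons.

**Step 7**
Reactants: 16 methyl 2-hydroxyacetate (methyl glycolate)
Product: 17 methyl 2-(methoxymethoxy)acetate
Conditions: MOMCl, i-Pr2NEt, CH2Cl2, 0 → 20 °C
Reagents that add atoms: chloromethyl methyl ether, COCCl
Why: Standard methoxymethyl ether formation on a primary alcohol; the amine base avoids alkoxide-induced transesterification or Claisen self-condensation.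

**Step 8**
Reactants: 17 methyl 2-(methoxymethoxy)acetate
Product: 18 N-methoxy-2-(methoxymethoxy)-N-methylacetamide
Conditions: MeNH(OMe)·HCl, i-PrMgCl, THF, −20 → 0 °C
Reagents that add atoms: N,O-dimethylhydroxylamine hydrochloride, CNOC.Cl
Why: Aminolysis of the ester by the chloromagnesium amide of N,O-dimethylhydroxylamine (Weinreb amide synthesis), fast at low temperature for an unhindered α-alkoxy ester.

**Step 9**
Reactants: 15 1,3,5-tris(methoxymethoxy)benzene; 18 N-methoxy-2-(methoxymethoxy)-N-methylacetamide
Product: 20 2-(methoxymethoxy)-1-[2,4,6-tris(methoxymethoxy)phenyl]ethanone, via aryllithium 19 (not isolated)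
Conditions: n-BuLi, THF, 0 °C; then 18, −78 → 0 °C; NH4Cl (aq.)
Reagents that add atoms: none
Why: Directed ortho-metalation at the position between two coordinating acetal oxygens gives 19, and Weinreb ketone synthesis follows. The chelated tetrahedral adduct survives until work-up, so neither over-addition nor enolisation of the product ketone can occur.

**Step 10**
Reactants: 20 2-(methoxymethoxy)-1-[2,4,6-tris(methoxymethoxy)phenyl]ethanone; 13 ethyl 4-(methoxymethoxy)-3,5-bis(3-methylbut-2-enyl)benzoate
Product: 21 2-(methoxymethoxy)-1-[4-(methoxymethoxy)-3,5-bis(3-methylbut-2-enyl)phenyl]-3-[2,4,6-tris(methoxymethoxy)phenyl]propane-1,3-dione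
Conditions: NaH (3 equiv), THF, 0 → 65 °C; then AcOH
Reagents that add atoms: none
Why: Crossed Claisen condensation of a ketone enolate with a non-enolisable aryl ester, driven by deprotonation of the 2-alkoxy-1,3-diketone formed. The carbonyl of 20 is shielded by two ortho acetal groups, so self-condensation is suppressed, and the acetal oxygen of 13 is twisted out of conjugation by its two ortho substituents, so the ester keeps its electrophilicity.

**Step 11**
Reactants: 21 2-(methoxymethoxy)-1-[4-(methoxymethoxy)-3,5-bis(3-methylbut-2-enyl)phenyl]-3-[2,4,6-tris(methoxymethoxy)phenyl]propane-1,3-dione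
Product: 23 3,5,7-trihydroxy-2-[4-hydroxy-3,5-bis(3-methylbut-2-enyl)phenyl]chromen-4-one, via pentahydroxy diketone 22 (not isolated)
Conditions: HCl (aq., 3 M), MeOH, 45 °C
Reagents that add atoms: none
Why: Acid-catalysed acetal exchange with methanol removes the five methoxymethyl groups. The ortho-hydroxyaryl 2-hydroxy-1,3-diketone then closes ring C by hemiketalisation at the ring B carbonyl and loss of water, the usual cyclodehydration of flavone synthesis. The two ortho hydroxyls of ring A are equivalent, so only one chromenone can form.

## Compound list

1 | diethyl 3-oxopentanedioate | CCOC(=O)CC(=O)CC(=O)OCC | starting material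
2 | 1-bromo-3-methylbut-2-ene | CC(C)=CCBr | starting material
3 | diethyl 2-(3-methylbut-2-enyl)-3-oxopentanedioate (racemic) | CCOC(=O)CC(=O)C(CC=C(C)C)C(=O)OCC | intermediate (not isolated)
4 | diethyl 2,4-bis(3-methylbut-2-enyl)-3-oxopentanedioate (mixture of diastereomers) | CCOC(=O)C(CC=C(C)C)C(=O)C(CC=C(C)C)C(=O)OCC | intermediate
5 | 2,4-bis(3-methylbut-2-enyl)-3-oxopentanedioic acid (mixture of diastereomers) | OC(=O)C(CC=C(C)C)C(=O)C(CC=C(C)C)C(=O)O | intermediate (not isolated)
6 | 2,10-dimethylundeca-2,9-dien-6-one | CC(C)=CCCC(=O)CCC=C(C)C | intermediate
7 | ethyl 3,3-diethoxypropanoate | CCOC(=O)CC(OCC)OCC | starting material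
8 | ethyl 2-(diethoxymethyl)-3-oxopropanoate (formed as its sodium enolate) | CCOC(=O)C(C=O)C(OCC)OCC | intermediate (not isolated)
9 | ethyl 2-formyl-3-oxopropanoate | CCOC(=O)C(C=O)C=O | intermediate
10 | ethyl (3Z)-2-formyl-9-methyl-4-(3-methylbut-2-enyl)-5-oxodeca-3,8-dienoate (racemic at C2, enolised in base) | CCOC(=O)C(C=O)/C=C(/CC=C(C)C)C(=O)CCC=C(C)C | intermediate (not isolated)
11 | ethyl 3,5-bis(3-methylbut-2-enyl)-4-oxocyclohexa-2,5-diene-1-carboxylate | CCOC(=O)C1C=C(CC=C(C)C)C(=O)C(CC=C(C)C)=C1 | intermediate (not isolated)
12 | ethyl 4-hydroxy-3,5-bis(3-methylbut-2-enyl)benzoate | CCOC(=O)c1cc(CC=C(C)C)c(O)c(CC=C(C)C)c1 | intermediate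
13 | ethyl 4-(methoxymethoxy)-3,5-bis(3-methylbut-2-enyl)benzoate | CCOC(=O)c1cc(CC=C(C)C)c(OCOC)c(CC=C(C)C)c1 | intermediate
14 | phloroglucinol (benzene-1,3,5-triol) | Oc1cc(O)cc(O)c1 | starting material
15 | 1,3,5-tris(methoxymethoxy)benzene | COCOc1cc(OCOC)cc(OCOC)c1 | intermediate
16 | methyl 2-hydroxyacetate | COC(=O)CO | starting material
17 | methyl 2-(methoxymethoxy)acetate | COCOCC(=O)OC | intermediate
18 | N-methoxy-2-(methoxymethoxy)-N-methylacetamide | COCOCC(=O)N(C)OC | intermediate
19 | [2,4,6-tris(methoxymethoxy)phenyl]lithium | [Li]c1c(OCOC)cc(OCOC)cc1OCOC | intermediate (not isolated)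
20 | 2-(methoxymethoxy)-1-[2,4,6-tris(methoxymethoxy)phenyl]ethanone | COCOCC(=O)c1c(OCOC)cc(OCOC)cc1OCOC | intermediate
21 | 2-(methoxymethoxy)-1-[4-(methoxymethoxy)-3,5-bis(3-methylbut-2-enyl)phenyl]-3-[2,4,6-tris(methoxymethoxy)phenyl]propane-1,3-dione (racemic, in equilibrium with its enols) | COCOC(C(=O)c1cc(CC=C(C)C)c(OCOC)c(CC=C(C)C)c1)C(=O)c1c(OCOC)cc(OCOC)cc1OCOC | intermediate
22 | 2-hydroxy-1-[4-hydroxy-3,5-bis(3-methylbut-2-enyl)phenyl]-3-(2,4,6-trihydroxyphenyl)propane-1,3-dione (racemic) | CC(C)=CCc1cc(C(=O)C(O)C(=O)c2c(O)cc(O)cc2O)cc(CC=C(C)C)c1O | intermediate (not isolated)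
23 | 3,5,7-trihydroxy-2-[4-hydroxy-3,5-bis(3-methylbut-2-enyl)phenyl]chromen-4-one | CC(C)=CCc1cc(-c2oc3cc(O)cc(O)c3c(=O)c2O)cc(CC=C(C)C)c1O | target

## Step count and risks

Total steps: 11. Longest linear sequence: 6 steps (1, 2, 4, 5, 10, 11, from diethyl 3-oxopentanedioate); the ring A branch (7, 8, 9, then 10, 11) has 5.

**Step 4 (key step).** The first intermolecular aldol addition may be too slow. In hydroxide, 9 is a resonance-stabilised enolate and a weaker electrophile than the nitro analogue on which the method rests, and the unactivated ketone 6 is enolised only to a small extent. Self-aldolisation of 6 and gradual saponification of the ester could then dominate. Fallback, setting out from 2 and returning at 13: 2 is treated with Bu3SnLi to give tributyl(3-methylbut-2-enyl)stannane F1. Commercial ethyl 4-hydroxy-3,5-diiodobenzoate F2 is protected with MOMCl and NaH to give ethyl 3,5-diiodo-4-(methoxymethoxy)benzoate F3. A twofold Stille coupling of F3 with F1 (Pd(PPh3)4, DMF, 90 °C), which transfers the prenyl group mainly through its unsubstituted terminus, then gives 13 directly.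

**Step 1.** Regiocontrol of the second alkylation may be lost: alkylation at the already substituted carbon, a third alkylation and some O-alkylation would give mixtures that are hard to separate. Fallback, setting out from 2 and returning at 6: ethyl 3-oxobutanoate F4 is converted into its dianion (NaH, then n-BuLi) and alkylated with 2 at the terminal carbon to give ethyl 7-methyl-3-oxooct-6-enoate F5. The monoanion of F5 (NaH, THF) is alkylated with 2 at C2 to give ethyl 7-methyl-2-(3-methylbut-2-enyl)-3-oxooct-6-enoate F6. Saponification and decarboxylation as in step 2 give 6; each alkylation site is fixed by the order of deprotonation.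

**Step 10.** C-Acylation may stall, because the α-alkoxy enolate of 20 is hindered and the ester of 13 is only moderately electrophilic; prolonged heating with NaH then invites decomposition of the enolate. Fallback, setting out from 13 and returning at 21: 13 is reduced with i-Bu2AlH to [4-(methoxymethoxy)-3,5-bis(3-methylbut-2-enyl)phenyl]methanol F7 and oxidised with MnO2 to 4-(methoxymethoxy)-3,5-bis(3-methylbut-2-enyl)benzaldehyde F8. The lithium enolate of 20 (LiN(SiMe3)2, THF, −78 °C) adds to this far more reactive aldehyde to give 3-hydroxy-2-(methoxymethoxy)-3-[4-(methoxymethoxy)-3,5-bis(3-methylbut-2-enyl)phenyl]-1-[2,4,6-tris(methoxymethoxy)phenyl]propan-1-one F9 as a diastereomer mixture. Dess–Martin oxidation of the secondary alcohol, which leaves the alkenes alone, gives 21.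

**Step 11.** Once the 4'-hydroxyl is free, acid-promoted addition of it to a neighbouring prenyl alkene (chroman closure), or Markovnikov addition of HCl or methanol, may compete with cleavage of the hindered 4'-acetal and with cyclodehydration. Fallback, setting out from 12 and returning at 23: 12 is allylated (allyl bromide, K2CO3, DMF) to ethyl 3,5-bis(3-methylbut-2-enyl)-4-prop-2-enoxybenzoate F10. Condensation with 20 as in step 10 gives 2-(methoxymethoxy)-1-[3,5-bis(3-methylbut-2-enyl)-4-prop-2-enoxyphenyl]-3-[2,4,6-tris(methoxymethoxy)phenyl]propane-1,3-dione F11. The acid step is then run with the 4'-oxygen still masked, so no phenol can add to the alkenes, giving 3,5,7-trihydroxy-2-[3,5-bis(3-methylbut-2-enyl)-4-prop-2-enoxyphenyl]chromen-4-one F12. The allyl ether is finally removed without acid by Pd(PPh3)4 and morpholine in THF at 20 °C to give 23.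

## Further compounds

F1 | step 4 | tributyl(3-methylbut-2-enyl)stannane | CC(C)=CC[Sn](CCCC)(CCCC)CCCC
F2 | step 4 | ethyl 4-hydroxy-3,5-diiodobenzoate | CCOC(=O)c1cc(I)c(O)c(I)c1
F3 | step 4 | ethyl 3,5-diiodo-4-(methoxymethoxy)benzoate | CCOC(=O)c1cc(I)c(OCOC)c(I)c1
F4 | step 1 | ethyl 3-oxobutanoate | CCOC(=O)CC(C)=O
F5 | step 1 | ethyl 7-methyl-3-oxooct-6-enoate | CCOC(=O)CC(=O)CCC=C(C)C
F6 | step 1 | ethyl 7-methyl-2-(3-methylbut-2-enyl)-3-oxooct-6-enoate (racemic) | CCOC(=O)C(CC=C(C)C)C(=O)CCC=C(C)C
F7 | step 10 | [4-(methoxymethoxy)-3,5-bis(3-methylbut-2-enyl)phenyl]methanol | COCOc1c(CC=C(C)C)cc(CO)cc1CC=C(C)C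
F8 | step 10 | 4-(methoxymethoxy)-3,5-bis(3-methylbut-2-enyl)benzaldehyde | COCOc1c(CC=C(C)C)cc(C=O)cc1CC=C(C)C
F9 | step 10 | 3-hydroxy-2-(methoxymethoxy)-3-[4-(methoxymethoxy)-3,5-bis(3-methylbut-2-enyl)phenyl]-1-[2,4,6-tris(methoxymethoxy)phenyl]propan-1-one (mixture of diastereomers) | COCOC(C(O)c1cc(CC=C(C)C)c(OCOC)c(CC=C(C)C)c1)C(=O)c1c(OCOC)cc(OCOC)cc1OCOC
F10 | step 11 | ethyl 3,5-bis(3-methylbut-2-enyl)-4-prop-2-enoxybenzoate | CCOC(=O)c1cc(CC=C(C)C)c(OCC=C)c(CC=C(C)C)c1
F11 | step 11 | 2-(methoxymethoxy)-1-[3,5-bis(3-methylbut-2-enyl)-4-prop-2-enoxyphenyl]-3-[2,4,6-tris(methoxymethoxy)phenyl]propane-1,3-dione (racemic) | COCOC(C(=O)c1cc(CC=C(C)C)c(OCC=C)c(CC=C(C)C)c1)C(=O)c1c(OCOC)cc(OCOC)cc1OCOC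
F12 | step 11 | 3,5,7-trihydroxy-2-[3,5-bis(3-methylbut-2-enyl)-4-prop-2-enoxyphenyl]chromen-4-one | C=CCOc1c(CC=C(C)C)cc(-c2oc3cc(O)cc(O)c3c(=O)c2O)cc1CC=C(C)C
A1 | alternative 1 | 1-[2-hydroxy-4,6-bis(methoxymethoxy)phenyl]-3-[4-(methoxymethoxy)-3,5-bis(3-methylbut-2-enyl)phenyl]prop-2-yn-1-one | COCOc1cc(O)c(C(=O)C#Cc2cc(CC=C(C)C)c(OCOC)c(CC=C(C)C)c2)c(OCOC)c1
A2 | alternative 1 | 3-[4-(methoxymethoxy)-3,5-bis(3-methylbut-2-enyl)phenyl]prop-2-ynoic acid | COCOc1c(CC=C(C)C)cc(C#CC(=O)O)cc1CC=C(C)C
A3 | alternative 1 | 3,5-bis(methoxymethoxy)-2-(trimethylsilyl)phenyl trifluoromethanesulfonate | COCOc1cc(OCOC)c([Si](C)(C)C)c(OS(=O)(=O)C(F)(F)F)c1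
A4 | alternative 2 | 5,7-bis(methoxymethoxy)-2-[4-(methoxymethoxy)-3,5-bis(3-methylbut-2-enyl)phenyl]chromen-4-one | COCOc1cc(OCOC)c2c(=O)cc(-c3cc(CC=C(C)C)c(OCOC)c(CC=C(C)C)c3)oc2c1
A5 | alternative 2 | 2-iodo-3,5-bis(methoxymethoxy)phenol | COCOc1cc(O)c(I)c(OCOC)c1
A6 | alternative 2 | 5-ethynyl-2-(methoxymethoxy)-1,3-bis(3-methylbut-2-enyl)benzene | COCOc1c(CC=C(C)C)cc(C#C)cc1CC=C(C)C
A7 | alternative 3 | (E)-3-[4-(methoxymethoxy)-3,5-bis(3-methylbut-2-enyl)phenyl]-1-(2,4,6-trihydroxyphenyl)prop-2-en-1-one | O=C(/C=C/c1cc(CC=C(C)C)c(OCOC)c(CC=C(C)C)c1)c1c(O)cc(O)cc1O
A8 | alternative 3 | methyl (E)-9-[4-(methoxymethoxy)-3,5-bis(3-methylbut-2-enyl)phenyl]-3,5,7-trioxonon-8-enoate | COC(=O)CC(=O)CC(=O)CC(=O)/C=C/c1cc(CC=C(C)C)c(OCOC)c(CC=C(C)C)c1
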